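**Retrosynthetic overview**

1. The target is 5,7-dihydroxy-6,8-dimethyl-2-nonadecylchromone. The last disconnection cuts the exocyclic bond from C2 of the pyranone ring (ring B) to C1' of the chain and, in the same operation, the ring bond O1–C2. This leads back to an open-chain α-oxo ketene dithioacetal and a nonadecyl cuprate.
2. Enabling feature: C2 of ring B is bound to O1 and conjugated through C3 with the C4 carbonyl, so it is a vinylogous ester carbon at the carboxylic acid oxidation level. It can be carried as a C(SMe)2 carbon that accepts first the C19 nucleophile and then the phenolic oxygen, each by addition–elimination. Ring A (oxygens at C5, C7 and C8a, methyls at C6 and C8) is symmetric about the C4a···C7 axis, so either ortho oxygen closes to the same chromone.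
3. The dithioacetal comes from the tris-MOM ether of 2,4,6-trihydroxy-3,5-dimethylacetophenone (CS2, MeI), itself made from commercial phloroacetophenone by double C-methylation. The chain comes from 1-bromononadecane via its Grignard reagent.
4. Ring order: ring A is bought; ring B is closed and aromatised last, in the key step, which also frees the two hydroxyl groups.

Key step: step 5

Remark: the target has no stereocentre; the C=C geometry of intermediates 8 and 9 is lost on ring closure and is left undefined.

**Route**

Step 1
Reactants: 1 1-(2,4,6-trihydroxyphenyl)ethanone (phloroacetophenone)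
Product: 2 1-(2,4,6-trihydroxy-3,5-dimethylphenyl)ethanone
Conditions: NaOMe (3.0 equiv), MeI (2.1 equiv), MeOH, 0 °C to reflux; aq. HCl work-up
Reagents that add atoms: iodomethane, CI
Why: The phloroglucinol phenoxide is an ambident, carbon-nucleophilic enolate, so in methanol MeI should alkylate the two free ring carbons rather than oxygen (known C-methylation of acylphloroglucinols), with the MeI charge limited to two equivalents to hold back the dearomatised gem-dimethyl product.

Step 2
Reactants: 2 1-(2,4,6-trihydroxy-3,5-dimethylphenyl)ethanone
Product: 3 1-[2,4,6-tris(methoxymethoxy)-3,5-dimethylphenyl]ethanone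
Conditions: NaH (3.3 equiv), MOMCl (3.6 equiv), DMF, 0 °C to rt
Reagents that add atoms: chloromethyl methyl ether, COCCl
Why: Williamson-type O-alkylation of the three sodium phenoxides with the hard electrophile MOMCl should give the tris-acetal; NaH is needed to break the hydrogen bond of the last ortho hydroxyl to the acetyl group, and the acetals survive the bases and organometallics that follow yet fall in the acidic finish of step 5.

Step 3
Reactants: 3 1-[2,4,6-tris(methoxymethoxy)-3,5-dimethylphenyl]ethanone
Product: 4 3,3-bis(methylsulfanyl)-1-[2,4,6-tris(methoxymethoxy)-3,5-dimethylphenyl]prop-2-en-1-one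
Conditions: t-BuOK (2.2 equiv), CS2 (1.1 equiv), THF, 0 °C; then MeI (2.2 equiv), 0 °C to rt
Reagents that add atoms: carbon disulfide, S=C=S; iodomethane, CI
Why: The methyl ketone enolate adds to CS2 and the ene-dithiolate dianion is S-methylated twice, the standard synthesis of α-oxo ketene dithioacetals; the acetyl CH3 is the only acidic site and the MOM acetals are inert to base and MeI.

Step 4
Reactants: 5 1-bromononadecane
Product: 6 nonadecylmagnesium bromide (titrated THF solution, used directly)
Conditions: Mg turnings (1.3 equiv), I2 (cat.), THF, 45 °C, slow addition of 5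
Reagents that add atoms: magnesium, [Mg]
Why: Grignard formation by insertion of magnesium into the primary C–Br bond; warm THF keeps the waxy bromide dissolved and slow addition limits Wurtz homocoupling.

Step 5
Reactants: 4 3,3-bis(methylsulfanyl)-1-[2,4,6-tris(methoxymethoxy)-3,5-dimethylphenyl]prop-2-en-1-one, 6 nonadecylmagnesium bromide
Product: 10 5,7-dihydroxy-6,8-dimethyl-2-nonadecyl-4H-chromen-4-one, via dinonadecylcuprate 7 (not isolated), via tris-MOM methylsulfanyl enone 8 (not isolated), via trihydroxy methylsulfanyl enone 9 (not isolated)
Conditions: 6 (2.2 equiv), CuBr·SMe2 (1.1 equiv), THF, −40 °C; then 4, −40 to −10 °C; then MeOH, conc. HCl, same flask, 60 °C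
Reagents that add atoms: none
Why: The soft cuprate 7 should add in 1,4-fashion to the bis(methylsulfanyl)methylene carbon of 4 and the adduct should expel methanethiolate (vinylic addition–elimination), which forms the C2–C1' bond and gives vinylogous thioester 8; this is the known behaviour of α-oxo ketene dithioacetals towards organocuprates. Methanolic HCl then cleaves the three MOM acetals to 9, and an ortho hydroxyl adds to the same carbon in a 6-endo-trig conjugate addition with loss of a second MeSH, which closes and aromatises the pyranone ring; the closest known type is the acid-induced cyclisation of 2'-hydroxyaryl β-(methylsulfanyl) enones and of 1-(2-hydroxyaryl)-1,3-diketones to chromones. No stereocentre is formed, and the E/Z geometry of 8 and 9 is irrelevant. The step needs 1,4- over 1,2-addition, which the copper reagent and the two ortho substituents that shield the aryl ketone should secure, and mono- over double substitution, which one equivalent of cuprate at low temperature should secure because the first adduct stays an enolate until it loses thiolate. Ring-closure regiochemistry is not an issue because the two ortho oxygens of the symmetric aryl ring are equivalent, and hydrolysis of 8 or 9 to the 1,3-diketone would only feed the same chromone by cyclodehydration.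

**Compound list**

1 | 1-(2,4,6-trihydroxyphenyl)ethanone (phloroacetophenone) | CC(=O)c1c(O)cc(O)cc1O | starting material
2 | 1-(2,4,6-trihydroxy-3,5-dimethylphenyl)ethanone | CC(=O)c1c(O)c(C)c(O)c(C)c1O | intermediate
3 | 1-[2,4,6-tris(methoxymethoxy)-3,5-dimethylphenyl]ethanone | CC(=O)c1c(OCOC)c(C)c(OCOC)c(C)c1OCOC | intermediate
4 | 3,3-bis(methylsulfanyl)-1-[2,4,6-tris(methoxymethoxy)-3,5-dimethylphenyl]prop-2-en-1-one | CSC(SC)=CC(=O)c1c(OCOC)c(C)c(OCOC)c(C)c1OCOC | intermediate
5 | 1-bromononadecane | CCCCCCCCCCCCCCCCCCCBr | starting material
6 | nonadecylmagnesium bromide | CCCCCCCCCCCCCCCCCCC[Mg]Br | intermediate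
7 | bromomagnesium dinonadecylcuprate | CCCCCCCCCCCCCCCCCCC[Cu-]CCCCCCCCCCCCCCCCCCC.[Mg+]Br | intermediate (not isolated)
8 | 3-(methylsulfanyl)-1-[2,4,6-tris(methoxymethoxy)-3,5-dimethylphenyl]docos-2-en-1-one (E/Z mixture) | CCCCCCCCCCCCCCCCCCCC(SC)=CC(=O)c1c(OCOC)c(C)c(OCOC)c(C)c1OCOC | intermediate (not isolated)
9 | 3-(methylsulfanyl)-1-(2,4,6-trihydroxy-3,5-dimethylphenyl)docos-2-en-1-one (E/Z mixture) | CCCCCCCCCCCCCCCCCCCC(SC)=CC(=O)c1c(O)c(C)c(O)c(C)c1O | intermediate (not isolated)
10 | 5,7-dihydroxy-6,8-dimethyl-2-nonadecyl-4H-chromen-4-one | CCCCCCCCCCCCCCCCCCCc1cc(=O)c2c(O)c(C)c(O)c(C)c2o1 | target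

**Step count and risks**

Total step count: 5. Longest linear sequence: 4 steps (1 → 2 → 3 → 4 → 10); step 4 is a side branch that prepares the chain reagent.

Steps most likely to fail:

Step 5. Both methylsulfanyl groups may be displaced, the reagent may attack the ketone in 1,2-fashion, or the long-chain organometallic may precipitate at low temperature so that alkyl transfer stays incomplete. The fallback forms the same C2–C1' bond on a preformed ring B by copper-catalysed conjugate addition; it sets out from compound 2 and comes back at compound 10. Compound 2 is protected on the two non-chelated hydroxyls (MOMCl 2.2 equiv, iPr2NEt, CH2Cl2) to give 1-[2-hydroxy-4,6-bis(methoxymethoxy)-3,5-dimethylphenyl]ethanone F1. Condensation with DMF dimethyl acetal in toluene at 90 °C gives the enaminone (E)-3-(dimethylamino)-1-[2-hydroxy-4,6-bis(methoxymethoxy)-3,5-dimethylphenyl]prop-2-en-1-one F2. Stirring with silica gel or dilute AcOH closes this, with loss of dimethylamine, to 5,7-bis(methoxymethoxy)-6,8-dimethyl-4H-chromen-4-one F3. Grignard reagent 6 with CuBr·SMe2 (10 mol %) in THF at −30 °C should add 1,4 to give racemic 5,7-bis(methoxymethoxy)-6,8-dimethyl-2-nonadecylchroman-4-one F4. Dehydrogenation with IBX in DMSO at 80 °C gives 5,7-bis(methoxymethoxy)-6,8-dimethyl-2-nonadecyl-4H-chromen-4-one F5, and HCl in MeOH at 50 °C removes the MOM groups to give 10.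

Step 1. Alkylation may stop at the mono-methyl stage, run on to the dearomatised gem-dimethyl cyclohexadienone, or go to oxygen. The fallback introduces each methyl as an aminomethyl group and then cleaves the C–N bonds reductively; it sets out from compound 1 and comes back at compound 2. Double Mannich reaction of 1 (aq. CH2O, Me2NH, EtOH, rt) stops cleanly at one CH2NMe2 group per free ring carbon and gives 1-[3,5-bis[(dimethylamino)methyl]-2,4,6-trihydroxyphenyl]ethanone F6. Hydrogenolysis of the two benzylic C–N bonds (H2, Pd/C, AcOH, 60 °C), a known route from phenolic Mannich bases to ortho-methylphenols, then gives 2.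

Step 3. The second deprotonation and S-alkylation may stay incomplete, or MeI may alkylate the ketone enolate before it has added to CS2. The fallback separates C–C bond formation from S-methylation; it sets out from compound 3 and comes back at compound 4. Thio-Claisen condensation of the enolate of 3 with dimethyl trithiocarbonate (NaH, THF–DMF) gives the isolable β-oxo dithioester methyl 3-oxo-3-[2,4,6-tris(methoxymethoxy)-3,5-dimethylphenyl]propanedithioate F7. Its soft enethiolate is then S-methylated under mild conditions (MeI, K2CO3, acetone) to give 4.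

**Further compounds**

F1 | step 5 | 1-[2-hydroxy-4,6-bis(methoxymethoxy)-3,5-dimethylphenyl]ethanone | CC(=O)c1c(O)c(C)c(OCOC)c(C)c1OCOC
F2 | step 5 | (E)-3-(dimethylamino)-1-[2-hydroxy-4,6-bis(methoxymethoxy)-3,5-dimethylphenyl]prop-2-en-1-one | CN(C)/C=C/C(=O)c1c(O)c(C)c(OCOC)c(C)c1OCOC
F3 | step 5 | 5,7-bis(methoxymethoxy)-6,8-dimethyl-4H-chromen-4-one | O=c1ccoc2c(C)c(OCOC)c(C)c(OCOC)c12
F4 | step 5 | racemic 5,7-bis(methoxymethoxy)-6,8-dimethyl-2-nonadecylchroman-4-one | CCCCCCCCCCCCCCCCCCCC1CC(=O)c2c(OCOC)c(C)c(OCOC)c(C)c2O1
F5 | step 5 | 5,7-bis(methoxymethoxy)-6,8-dimethyl-2-nonadecyl-4H-chromen-4-one | CCCCCCCCCCCCCCCCCCCc1cc(=O)c2c(OCOC)c(C)c(OCOC)c(C)c2o1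
F6 | step 1 | 1-[3,5-bis[(dimethylamino)methyl]-2,4,6-trihydroxyphenyl]ethanone | CC(=O)c1c(O)c(CN(C)C)c(O)c(CN(C)C)c1O
F7 | step 3 | methyl 3-oxo-3-[2,4,6-tris(methoxymethoxy)-3,5-dimethylphenyl]propanedithioate | CSC(=S)CC(=O)c1c(OCOC)c(C)c(OCOC)c(C)c1OCOC
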